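**Retrosynthetic overview**
1. Last ring (the carbocycle of the 2-oxabicyclo[2.2.2]octane, spiro C8): the C4–C8 bond is made by capture of an oxan-2-ylium ion by the enol of a 3-methyl β-keto-δ-lactone.
2. Second ring (β-keto-δ-lactone), the key step: ring expansion oxetan-2-one → oxane-2,4-dione by inserting the C=O of an α-methyl aldehyde into (R)-methylketene dimer.
3. First ring (oxane): methyl ketalisation of a δ-hydroxy ketone assembled from (S)-methylketene dimer, N-methoxy-N-methylamide and a syn α-methyl-β-silyloxy aldehyde (ring-opening/syn-aldol).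
4. The aldehyde comes from (2S,3S)-2,3-dimethyloxirane and vinylmagnesium bromide, then ozonolysis; both dimers come from one batch of methylketene made from 2-bromopropanoyl bromide.
5. Order of ring formation: oxane → δ-lactone → bicyclic carbocycle.

Assumption: (2S,3S)-2,3-dimethyloxirane is bought as the single enantiomer, 2-bromopropanoyl bromide is used as the racemate, and O-trimethylsilylquinidine gives the (S)-dimer while O-trimethylsilylquinine gives the (R)-dimer (if the sense is the reverse, the two catalysts are exchanged).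

**Route**

Step 1
Reactants: 1 (2S,3S)-2,3-dimethyloxirane; 2 vinylmagnesium bromide
Product: 4 triethyl{[(2S,3S)-3-methylpent-4-en-2-yl]oxy}silane, via bromomagnesium alkoxide 3 (not isolated)
Conditions: CuI (10 mol%), THF, −30 → 0 °C; then Et3SiCl, imidazole, DMF, 0 °C → rt
Reagents that add atoms: chlorotriethylsilane, CC[Si](CC)(CC)Cl
Why: Copper-catalysed SN2 opening of the C2-symmetric trans-epoxide by the vinyl Grignard reagent inverts the attacked carbon and so fixes the syn (2S,3S) relationship, and the alkoxide 3 is silylated in the same pot so that the volatile alcohol is never isolated.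

Step 2
Reactants: 4 triethyl{[(2S,3S)-3-methylpent-4-en-2-yl]oxy}silane
Product: 5 (2R,3S)-2-methyl-3-[(triethylsilyl)oxy]butanal
Conditions: O3, CH2Cl2, −78 °C; then PPh3, −78 °C → rt
Reagents that add atoms: ozone, [O-][O+]=O
Why: Ozonolysis with reductive work-up cleaves the terminal alkene to the aldehyde under neutral conditions that leave the silyl ether and the α-stereocentre untouched.

Step 3
Reactants: 6 2-bromopropanoyl bromide (racemic)
Product: 7 methylketene (prop-1-en-1-one), collected as a THF solution at −78 °C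
Conditions: activated Zn dust (1.1 equiv), THF, −10 °C, reduced pressure, ketene co-distilled with THF into a −78 °C receiver; solution divided into two halves and used the same day
Reagents that add atoms: none
Why: Zinc inserts into the α C–Br bond and the zinc enolate loses bromide (reductive 1,2-dehalogenation of an α-haloacyl halide), and co-distillation takes the ketene away from ZnBr2 before it can dimerise without control; no stereocentre is formed.

Step 4
Reactants: 7 methylketene (2 equiv, first half of the solution)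
Product: 8 (3S,4Z)-4-ethylidene-3-methyloxetan-2-one
Conditions: O-trimethylsilylquinidine (2 mol%), THF, −78 °C, 4 h; used as its THF solution
Reagents that add atoms: none
Why: The cinchona-derived nucleophilic catalyst adds to one ketene to give an ammonium enolate that acylates a second ketene and lactonises (catalytic asymmetric ketene dimerisation) to the Z enol β-lactone, the catalyst setting C3 as S.

Step 5
Reactants: 8 (3S,4Z)-4-ethylidene-3-methyloxetan-2-one; 5 (2R,3S)-2-methyl-3-[(triethylsilyl)oxy]butanal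
Product: 11 (2S)-2-[(2S,3S,4R,5S,6S)-4-hydroxy-2-methoxy-3,5,6-trimethyloxan-2-yl]-N-methoxy-N-methylpropanamide, via lithium enolate 9 (not isolated), via aldol adduct 10 (not isolated)
Conditions: MeNHOMe·HCl, n-BuLi (2 equiv), THF, −78 °C; 8; then 5, −78 °C; aq NH4Cl; crude product in MeOH, pyridinium p-toluenesulfonate (10 mol%), 0 °C → rt
Reagents that add atoms: N,O-dimethylhydroxylamine hydrochloride (used as its lithium amide), CNOC.Cl; methanol, CO
Why: The known amide-triggered ring-opening of the ketene dimer gives the Z lithium enolate 9, whose chelated chair aldol with 5 is syn to the resident methyl group and syn at the new C4/C5 pair of 10 and anti-Felkin towards the aldehyde (Z-enolate preference, matched case), after which acidic methanol removes the silyl group and closes the oxane as its axial methyl ketal (anomeric control).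

Step 6
Reactants: 11 (2S)-2-[(2S,3S,4R,5S,6S)-4-hydroxy-2-methoxy-3,5,6-trimethyloxan-2-yl]-N-methoxy-N-methylpropanamide
Product: 12 (2S,3S,4R,5R,6S)-2-methoxy-2-{(2S)-1-[methoxy(methyl)amino]-1-oxopropan-2-yl}-3,5,6-trimethyloxan-4-yl acetate
Conditions: Ac2O, 4-(dimethylamino)pyridine (cat.), pyridine, CH2Cl2, 0 °C → rt
Reagents that add atoms: acetic anhydride, CC(=O)OC(C)=O
Why: Nucleophile-catalysed acylation of the only free (secondary, equatorial) alcohol, with the ketal and the Weinreb amide inert and no free ketone present that could lose acetate by β-elimination.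

Step 7
Reactants: 12 (2S,3S,4R,5R,6S)-2-methoxy-2-{(2S)-1-[methoxy(methyl)amino]-1-oxopropan-2-yl}-3,5,6-trimethyloxan-4-yl acetate
Product: 13 (2S,3S,4R,5R,6S)-2-methoxy-3,5,6-trimethyl-2-[(2R)-1-oxopropan-2-yl]oxan-4-yl acetate
Conditions: Cp2Zr(H)Cl (1.5 equiv), THF, rt, 20 min; then wet silica gel
Reagents that add atoms: none
Why: Hydrozirconation of the amide carbonyl gives a zirconated hemiaminal that releases the aldehyde only on work-up, a reduction of tertiary amides known to spare esters and ketals and not to epimerise the α-stereocentre.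

Step 8
Reactants: 7 methylketene (2 equiv, second half of the solution)
Product: 14 (3R,4Z)-4-ethylidene-3-methyloxetan-2-one
Conditions: O-trimethylsilylquinine (2 mol%), THF, −78 °C, 4 h, run side by side with step 4; THF solution stored at −20 °C until used
Reagents that add atoms: none
Why: The same catalytic asymmetric ketene dimerisation as in step 4, run with the pseudoenantiomeric alkaloid so that C3 is set as R.

Step 9
Reactants: 13 (2S,3S,4R,5R,6S)-2-methoxy-3,5,6-trimethyl-2-[(2R)-1-oxopropan-2-yl]oxan-4-yl acetate; 14 (3R,4Z)-4-ethylidene-3-methyloxetan-2-one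
Product: 17 (2S,3S,4R,5R,6S)-2-{(1R)-1-[(2R,3R)-3,5-dimethyl-4,6-dioxooxan-2-yl]ethyl}-2-methoxy-3,5,6-trimethyloxan-4-yl acetate, via thioester enolate 15 (not isolated), via lithium aldolate 16 (not isolated)
Conditions: PhSH, n-BuLi, THF, −78 °C (PhSLi, 1.05 equiv); 14 (1.15 equiv), 10 min; then 13, −78 → 0 °C; aq NH4Cl; product used crude
Reagents that add atoms: none
Why: Proposed new method: PhSLi acylates at the lactone carbonyl of 14 just as amide nucleophiles do in the known ring-opening/aldol of methylketene dimer and unveils the Z lithium enolate 15, which adds to 13 through a closed chair transition state in the anti-Felkin sense (matched with the 2-methyl group of 15) to set the carbinol carbon (later C1 of the bicycle) anti to the side-chain methyl, and the δ-alkoxide 16 then expels thiolate from the activated thioester (6-exo-trig) so that the four-membered enol lactone is expanded by the aldehyde C=O to the six-membered oxane-2,4-dione; the closest known reaction types are the amide-triggered ketene-dimer opening/aldol and the TiCl4-mediated diketene–aldehyde synthesis of 5,6-dihydro-4-hydroxy-2-pyranones (acyl-transfer ring expansion).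

Step 10
Reactants: 17 (2S,3S,4R,5R,6S)-2-{(1R)-1-[(2R,3R)-3,5-dimethyl-4,6-dioxooxan-2-yl]ethyl}-2-methoxy-3,5,6-trimethyloxan-4-yl acetate
Product: 19 (1S,3'S,4R,4'R,5'R,6S,6'S,7R,8S)-3',4,5',6,6',7-hexamethyl-3,5-dioxospiro[2-oxabicyclo[2.2.2]octane-8,2'-oxan]-4'-yl acetate (target), via oxocarbenium ion 18 (not isolated)
Conditions: CF3CO2H (5 equiv), CH2Cl2, 0 → 40 °C
Reagents that add atoms: none
Why: Acid ionises the methyl ketal to the oxan-2-ylium ion 18, which is captured at carbon by the enol of the β-keto lactone (intramolecular Mukaiyama/Prins-type C-alkylation of a 1,3-dicarbonyl, 6-enolendo-exo-trig) along the axial trajectory of the oxane to set spiro C8, while bridgehead C4 is fixed by the lactone tether and the C6 methyl (α to the ketone, formed as the 6-epimer from the syn aldol) equilibrates through the enol to the less hindered face next to the oxygen bridge.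

**Compound list**
1 | (2S,3S)-2,3-dimethyloxirane | C[C@@H]1O[C@H]1C | starting material
2 | vinylmagnesium bromide | C=C[Mg]Br | starting material
3 | bromomagnesium (2S,3S)-3-methylpent-4-en-2-olate | C=C[C@H](C)[C@H](C)O[Mg]Br | intermediate
4 | triethyl{[(2S,3S)-3-methylpent-4-en-2-yl]oxy}silane | C=C[C@H](C)[C@H](C)O[Si](CC)(CC)CC | intermediate
5 | (2R,3S)-2-methyl-3-[(triethylsilyl)oxy]butanal | O=C[C@H](C)[C@H](C)O[Si](CC)(CC)CC | intermediate
6 | 2-bromopropanoyl bromide (racemic) | CC(Br)C(=O)Br | starting material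
7 | methylketene (prop-1-en-1-one) | CC=C=O | intermediate
8 | (3S,4Z)-4-ethylidene-3-methyloxetan-2-one | C/C=C1\OC(=O)[C@H]1C | intermediate
9 | lithium (2Z,4S)-5-[methoxy(methyl)amino]-4-methyl-5-oxopent-2-en-3-olate | C/C=C(\[O-])[C@H](C)C(=O)N(C)OC.[Li+] | intermediate
10 | (2S,4S,5R,6S,7S)-5-hydroxy-N-methoxy-N,2,4,6-tetramethyl-3-oxo-7-[(triethylsilyl)oxy]octanamide | O[C@H]([C@H](C)[C@H](C)O[Si](CC)(CC)CC)[C@H](C)C(=O)[C@H](C)C(=O)N(C)OC | intermediate
11 | (2S)-2-[(2S,3S,4R,5S,6S)-4-hydroxy-2-methoxy-3,5,6-trimethyloxan-2-yl]-N-methoxy-N-methylpropanamide | O[C@@H]1[C@H](C)[C@H](C)O[C@](OC)([C@H](C)C(=O)N(C)OC)[C@H]1C | intermediate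
12 | (2S,3S,4R,5R,6S)-2-methoxy-2-{(2S)-1-[methoxy(methyl)amino]-1-oxopropan-2-yl}-3,5,6-trimethyloxan-4-yl acetate | CC(=O)O[C@@H]1[C@H](C)[C@H](C)O[C@](OC)([C@H](C)C(=O)N(C)OC)[C@H]1C | intermediate
13 | (2S,3S,4R,5R,6S)-2-methoxy-3,5,6-trimethyl-2-[(2R)-1-oxopropan-2-yl]oxan-4-yl acetate | CC(=O)O[C@@H]1[C@H](C)[C@H](C)O[C@](OC)([C@H](C)C=O)[C@H]1C | intermediate
14 | (3R,4Z)-4-ethylidene-3-methyloxetan-2-one | C/C=C1\OC(=O)[C@@H]1C | intermediate
15 | lithium (2Z,4R)-4-methyl-5-oxo-5-(phenylsulfanyl)pent-2-en-3-olate | C/C=C(\[O-])[C@@H](C)C(=O)Sc1ccccc1.[Li+] | intermediate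
16 | lithium δ-alkoxide of the S-phenyl 5-hydroxy-2,4-dimethyl-3-oxo-6-(oxan-2-yl)heptanethioate (2,4-syn; 4,5-syn; 5,6-anti; oxane as in 13) | CC(=O)O[C@@H]1[C@H](C)[C@H](C)O[C@](OC)([C@H](C)[C@H]([O-])[C@@H](C)C(=O)[C@@H](C)C(=O)Sc2ccccc2)[C@H]1C.[Li+] | intermediate
17 | (2S,3S,4R,5R,6S)-2-{(1R)-1-[(2R,3R)-3,5-dimethyl-4,6-dioxooxan-2-yl]ethyl}-2-methoxy-3,5,6-trimethyloxan-4-yl acetate (C5 of the dioxooxane ring unset; largely enolised) | CC(=O)O[C@@H]1[C@H](C)[C@H](C)O[C@](OC)([C@H](C)[C@@H]2OC(=O)C(C)C(=O)[C@@H]2C)[C@H]1C | intermediate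
18 | oxan-2-ylium (oxocarbenium) ion from 17 by loss of methoxide | CC(=O)O[C@@H]1[C@H](C)[C@H](C)[O+]=C([C@H](C)[C@@H]2OC(=O)C(C)C(=O)[C@@H]2C)[C@H]1C | intermediate
19 | (1S,3'S,4R,4'R,5'R,6S,6'S,7R,8S)-3',4,5',6,6',7-hexamethyl-3,5-dioxospiro[2-oxabicyclo[2.2.2]octane-8,2'-oxan]-4'-yl acetate | CC(=O)O[C@@H]1[C@H](C)[C@H](C)O[C@]2([C@H](C)[C@@H]3OC(=O)[C@@]2(C)C(=O)[C@H]3C)[C@H]1C | target

**Step count**
Total: 10 steps. Longest linear sequence: 7 steps (1, 2, 5, 6, 7, 9, 10).

**Three steps most likely to fail**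

Step 5. The aldol is a double stereodifferentiating reaction with a β-silyloxy aldehyde, and the in-line ketalisation must not epimerise the β-keto amide. The fallback sets out from 8 and 5 and comes back to the route at 13, using a reagent-controlled ethyl-ketone aldol and a late oxidation instead of the amide series. Reduction of 8 with LiAlH4 (THF, −78 °C) gives (2R)-1-hydroxy-2-methylpentan-3-one F1, which is protected with 4-methoxybenzyl trichloroacetimidate to give (2R)-1-[(4-methoxyphenyl)methoxy]-2-methylpentan-3-one F2. Its Sn(OTf)2/Et3N enolate adds to 5 to give the syn,syn aldol (2R,4S,5R,6S,7S)-5-hydroxy-1-[(4-methoxyphenyl)methoxy]-2,4,6-trimethyl-7-[(triethylsilyl)oxy]octan-3-one F3. Pyridinium p-toluenesulfonate in MeOH then gives (2R,3S,4R,5S,6S)-2-methoxy-2-{(2R)-1-[(4-methoxyphenyl)methoxy]propan-2-yl}-3,5,6-trimethyloxan-4-ol F4, and acetylation gives (2R,3S,4R,5R,6S)-2-methoxy-2-{(2R)-1-[(4-methoxyphenyl)methoxy]propan-2-yl}-3,5,6-trimethyloxan-4-yl acetate F5. DDQ frees (2R,3S,4R,5R,6S)-2-[(2R)-1-hydroxypropan-2-yl]-2-methoxy-3,5,6-trimethyloxan-4-yl acetate F6, and Dess–Martin oxidation gives 13. This also avoids the amide reduction of step 7.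

Step 9 (the proposed new ring expansion). Possible failures are proton transfer within the thioester enolate, retro-aldol before lactonisation, and loss of methanol from 13 under base. The fallback uses known chemistry, sets out from 13 and 14 and comes back at 17. The established opening of 14 with LiN(OMe)Me (THF, −78 °C) followed by addition of 13 gives the δ-hydroxy-β-keto Weinreb amide (2,4-syn; 4,5-syn; 5,6-anti) F7. Acid-catalysed lactonisation (camphorsulfonic acid, toluene, 40 °C) with loss of MeNHOMe gives 17, which in the same acidic medium may go on as in step 10.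

Step 10. The oxocarbenium ion may be captured at the enol oxygen (a spiroketal enol ether) instead of at carbon, proton loss to enol ethers could scramble C7 or C3', and the C6 equilibration may be slow. The fallback sets out from 17 and comes back at 19. O-silylation (t-BuMe2SiCl, imidazole, DMF) gives the 4-silyloxy-5,6-dihydro-2-pyranone F8. Me3SiOTf (cat.) with 2,6-di-tert-butylpyridine in CH2Cl2 at −78 °C then ionises the ketal, and the silyl enol ether can react only at carbon (intramolecular Mukaiyama reaction with a ketal). Brief CF3CO2H treatment to settle C6 gives 19.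

**Further compounds**
F1 | step 5 | (2R)-1-hydroxy-2-methylpentan-3-one | OC[C@@H](C)C(=O)CC
F2 | step 5 | (2R)-1-[(4-methoxyphenyl)methoxy]-2-methylpentan-3-one | CCC(=O)[C@H](C)COCc1ccc(OC)cc1
F3 | step 5 | (2R,4S,5R,6S,7S)-5-hydroxy-1-[(4-methoxyphenyl)methoxy]-2,4,6-trimethyl-7-[(triethylsilyl)oxy]octan-3-one | O[C@H]([C@H](C)[C@H](C)O[Si](CC)(CC)CC)[C@H](C)C(=O)[C@H](C)COCc1ccc(OC)cc1
F4 | step 5 | (2R,3S,4R,5S,6S)-2-methoxy-2-{(2R)-1-[(4-methoxyphenyl)methoxy]propan-2-yl}-3,5,6-trimethyloxan-4-ol | O[C@@H]1[C@H](C)[C@H](C)O[C@](OC)([C@H](C)COCc2ccc(OC)cc2)[C@H]1C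
F5 | step 5 | (2R,3S,4R,5R,6S)-2-methoxy-2-{(2R)-1-[(4-methoxyphenyl)methoxy]propan-2-yl}-3,5,6-trimethyloxan-4-yl acetate | CC(=O)O[C@@H]1[C@H](C)[C@H](C)O[C@](OC)([C@H](C)COCc2ccc(OC)cc2)[C@H]1C
F6 | step 5 | (2R,3S,4R,5R,6S)-2-[(2R)-1-hydroxypropan-2-yl]-2-methoxy-3,5,6-trimethyloxan-4-yl acetate | CC(=O)O[C@@H]1[C@H](C)[C@H](C)O[C@](OC)([C@H](C)CO)[C@H]1C
F7 | step 9 | δ-hydroxy-β-keto Weinreb amide: 6-(oxan-2-yl)-5-hydroxy-N-methoxy-N,2,4-trimethyl-3-oxoheptanamide (2,4-syn; 4,5-syn; 5,6-anti; oxane as in 13) | CC(=O)O[C@@H]1[C@H](C)[C@H](C)O[C@](OC)([C@H](C)[C@H](O)[C@@H](C)C(=O)[C@@H](C)C(=O)N(C)OC)[C@H]1C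
F8 | step 10 | tert-butyldimethylsilyl enol ether of 17 (4-silyloxy-3,5-dimethyl-5,6-dihydro-2H-pyran-2-one, oxane as in 17) | CC(=O)O[C@@H]1[C@H](C)[C@H](C)O[C@](OC)([C@H](C)[C@@H]2OC(=O)C(C)=C(O[Si](C)(C)C(C)(C)C)[C@@H]2C)[C@H]1C
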